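The tridepside is cut at the ring A–ring B ester and, more deeply, through ring B itself, which is grown directly on the ester oxygen of ring C. The feature used is the oxygen pair of ring B: C4–O must carry ring A, whereas C2–O ends as a free, chelated phenol. Photolysis of a ring C aryl 2-diazo-4-methyl-3-oxopent-4-enoate gives a vinylketene with the aryl ester on its substituted carbon. Ethoxyacetylene adds, and ring opening plus six-electron closure complete C3–C4, C1–C2 and C4–C5 in one operation. Ring B emerges with C4–OH free and C2–O masked as an ethyl ether, so the acylation with the ring A acid needs no selectivity.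

Key step: step 8

Remark (numbering): in every ring C1 bears the carbonyl group, C2 the oxygen next to it, C4 the para oxygen and C6 the methyl group; ring A also carries OCH3 at C5.
Remark (stereochemistry): the target has no stereocentre; the carbinol of step 7 and the cyclobutenone of step 8 form as racemates and lose their stereocentres within the same step.
Remark (design): ring A C5–OCH3 is a crowded ether that surplus BCl3 can attack, so the ether cleavage uses about one equivalent of BCl3 per carbonyl chelate and is kept apart from the hydrogenolysis.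

**Ring C phenol and diazo ketoester**

Step 1
Reactants: 1 orsellinic acid (2,4-dihydroxy-6-methylbenzoic acid)
Product: 2 benzyl 2,4-dihydroxy-6-methylbenzoate (benzyl orsellinate)
Conditions: BnBr, KHCO3, DMF, rt
Reagents that add atoms: benzyl bromide BrCc1ccccc1
Why: Carboxylate O-alkylation (SN2): KHCO3 ionises only the acid, so both phenols stay free, and room temperature avoids decarboxylation of 1.

Step 2
Reactants: 2 benzyl orsellinate
Product: 3 benzyl 2-hydroxy-4-(methoxymethoxy)-6-methylbenzoate
Conditions: MOMCl, i-Pr2NEt, CH2Cl2, 0 °C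
Reagents that add atoms: chloromethyl methyl ether COCCl
Why: Chemoselective Williamson-type etherification: C2–OH is tied up in a hydrogen bond to the ester carbonyl, so the amine base and MOMCl reach only C4–OH.

Step 3
Reactants: 3 benzyl 2-hydroxy-4-(methoxymethoxy)-6-methylbenzoate
Product: 4 benzyl 2-(benzyloxy)-4-(methoxymethoxy)-6-methylbenzoate
Conditions: BnBr, K2CO3, DMF, 60 °C
Reagents that add atoms: benzyl bromide BrCc1ccccc1
Why: Williamson ether synthesis: with C4–O blocked, K2CO3 in warm DMF ionises the chelated C2–OH, and the MOM acetal and the di-ortho-substituted ester tolerate the base.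

Step 4
Reactants: 4 benzyl 2-(benzyloxy)-4-(methoxymethoxy)-6-methylbenzoate
Product: 5 benzyl 2-(benzyloxy)-4-hydroxy-6-methylbenzoate (ring C phenol)
Conditions: HCl (cat.), MeOH–THF, 45 °C
Reagents that add atoms: none
Why: Acid-catalysed acetal exchange (MOM cleavage): the formaldehyde acetal is passed on to methanol, while the benzyl ether and the hindered benzyl ester are inert to dilute HCl.

Step 5
Reactants: 5 ring C phenol; 6 bromoacetyl bromide
Product: 7 benzyl 2-(benzyloxy)-4-(2-bromoacetoxy)-6-methylbenzoate
Conditions: pyridine, CH2Cl2, 0 °C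
Reagents that add atoms: none
Why: O-acylation of a phenol by an acyl halide (Einhorn conditions): the acyl bromide carbon reacts far faster than the CH2Br carbon, and 5 has only one free hydroxyl.

Step 6
Reactants: 7 ring C aryl bromoacetate
Product: 8 benzyl 2-(benzyloxy)-4-(2-diazoacetoxy)-6-methylbenzoate
Conditions: TsNHNHTs, DBU, THF, 0 °C
Reagents that add atoms: N,N'-ditosylhydrazine Cc1ccc(cc1)S(=O)(=O)NNS(=O)(=O)c1ccc(C)cc1
Why: Diazoacetate synthesis from a bromoacetate: the ditosylhydrazine anion displaces bromide (SN2) and DBU then drives out two sulfinate ions (Bamford–Stevens-type elimination), fast enough at 0 °C to spare both aryl-bound esters.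

Step 7
Reactants: 8 ring C aryl diazoacetate; 9 methacrolein
Product: 11 benzyl 2-(benzyloxy)-4-[(2-diazo-4-methyl-3-oxopent-4-enoyl)oxy]-6-methylbenzoate, via diazo carbinol 10 (not isolated)
Conditions: DBU (cat.), DMSO, rt; then IBX, rt
Reagents that add atoms: none
Why: Base-catalysed aldol-type 1,2-addition of a diazoacetate anion to an enal followed by IBX oxidation in the same DMSO solution, a known one-pot entry to 2-diazo-3-oxo esters; the carbinol centre of 10 forms without control (racemic) and is erased by the oxidation.

**Key step**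

Step 8
Reactants: 11 ring C aryl 2-diazo-4-methyl-3-oxopent-4-enoate; 12 ethoxyacetylene
Product: 17 benzyl 2-(benzyloxy)-4-[(2-ethoxy-4-hydroxy-6-methylbenzoyl)oxy]-6-methylbenzoate (B–C didepside), via vinylketene 13 (not isolated), via cyclobutenone 14 (not isolated), via dienylketene 15 (not isolated), via cyclohexadienone 16 (not isolated)
Conditions: 12 (4 equiv), ClCH2CH2Cl, 365 nm LED, 20 °C; excess 12 evaporated; toluene, 80 °C
Reagents that add atoms: none
Why: Proposed new method: excitation of the diazo dicarbonyl chromophore at 365 nm, where neither aryl ester absorbs and photo-Fries cleavage is avoided, expels N2 while the isopropenyl group shifts from the ketone carbon to the diazo carbon (Wolff rearrangement, the ketone-side group moving in preference to aryloxy), so that ketene 13 holds the future C4 as its C=O carbon and the future C1 as its substituted carbon. The electron-rich terminal carbon of 12 adds to the central ketene carbon (C3–C4) and the ethoxy-bearing carbon then closes onto C1 (C1–C2), a polar [2+2] cycloaddition that should give racemic cyclobutenone 14. At 80 °C 14 opens by reversible four-electron conrotation to 15, whose Z isomer (isopropenyl cis to the ketenyl group) closes the six-membered carbocycle of ring B by six-electron disrotatory electrocyclisation (C4–C5) to 16, and irreversible tautomerisation gives phenol 17 with no stereocentre left. The closest known reaction type is the Danheiser benzannulation in its diazo ketone form with alkoxy- and siloxyalkynes, which delivers resorcinol monoethers; the new element is the acceptor (aryl ester) on the ketene carbon. The step needs regioselectivity (OEt at C2, OH at C4) and periselectivity (four-membered closure of the dipolar adduct, not closure through the ester oxygen to a pyranone or through the isopropenyl CH2, which would exchange OH and OEt). The first is set by the polarisation of 12; the second is favoured because an ester carbonyl, and an aryl ester most of all, is a much poorer heterodiene terminus than the ketone carbonyl of true acylketenes, and because the internal methyl group twists the isopropenyl unit out of the plane that direct six-membered closure would need.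

**Ring A acid**

Step 9
Reactants: 18 2,4-dihydroxy-6-methylbenzaldehyde (orcylaldehyde)
Product: 19 2,4-bis(benzyloxy)-6-methylbenzaldehyde
Conditions: BnBr, K2CO3, DMF, 60 °C
Reagents that add atoms: benzyl bromide BrCc1ccccc1
Why: Double Williamson ether synthesis: excess BnBr and K2CO3 in warm DMF alkylate both the free 4-OH and the aldehyde-chelated 2-OH.

Step 10
Reactants: 19 2,4-bis(benzyloxy)-6-methylbenzaldehyde
Product: 21 2,4-bis(benzyloxy)-6-methylphenol, via aryl formate 20 (not isolated)
Conditions: mCPBA, CH2Cl2, 0 °C → rt; then KOH, MeOH–H2O, 0 °C; H3O+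
Reagents that add atoms: meta-chloroperbenzoic acid O=C(OO)c1cccc(Cl)c1
Why: Baeyer–Villiger (Dakin-type) oxidation: the electron-rich aryl group migrates in the Criegee adduct in preference to hydride, and brief saponification of formate 20 frees the phenol whose oxygen becomes ring A C5–O.

Step 11
Reactants: 21 2,4-bis(benzyloxy)-6-methylphenol
Product: 22 1,5-bis(benzyloxy)-2-methoxy-3-methylbenzene
Conditions: MeI, K2CO3, acetone, reflux
Reagents that add atoms: iodomethane CI
Why: Williamson methylation of the only free phenol fixes the methyl ether at ring A C5 without any regiochemical question.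

Step 12
Reactants: 22 1,5-bis(benzyloxy)-2-methoxy-3-methylbenzene
Product: 24 2,4-bis(benzyloxy)-5-methoxy-6-methylbenzaldehyde, via iminium chloride 23 (not isolated)
Conditions: POCl3, DMF, 0 → 60 °C; then H2O
Reagents that add atoms: N,N-dimethylformamide CN(C)C=O; water O
Why: Vilsmeier–Haack formylation: of the two free ring positions the one between CH3 and OBn (para to one benzyloxy group, ortho to the other) is attacked, since the CH flanked by two benzyloxy groups is shielded, as is the rule for orcinol diethers.

Step 13
Reactants: 24 2,4-bis(benzyloxy)-5-methoxy-6-methylbenzaldehyde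
Product: 25 2,4-bis(benzyloxy)-5-methoxy-6-methylbenzoic acid (ring A acid)
Conditions: NaClO2, NaH2PO4, 2-methyl-2-butene, t-BuOH–THF–H2O, rt
Reagents that add atoms: sodium chlorite [Na+].[O-]Cl=O
Why: Pinnick oxidation: chlorous acid converts the hindered aldehyde to the acid under near-neutral conditions, and 2-methyl-2-butene takes up HOCl before it can chlorinate ring A C3.

**Coupling and deprotection**

Step 14
Reactants: 25 ring A acid; 17 B–C didepside
Product: 27 fully protected tridepside (ring A 2,4-di-O-benzyl; ring B 2-O-ethyl; ring C 2-O-benzyl benzyl ester), via mixed anhydride 26 (not isolated)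
Conditions: (CF3CO)2O, toluene, rt
Reagents that add atoms: none
Why: Mixed-anhydride esterification, the standard depside coupling: TFAA turns the crowded, electron-rich acid into acylating agent 26, and 17 offers ring B C4–OH as its only hydroxyl.

Step 15
Reactants: 27 fully protected tridepside
Product: 28 dibenzyl tridepside (all three C2–OH free; ring A C4–OBn and ring C benzyl ester kept)
Conditions: BCl3 (3.3 equiv), C6HMe5, CH2Cl2, −78 → 0 °C; then H2O
Reagents that add atoms: none
Why: Chelation-directed ether cleavage: BCl3 binds each ester carbonyl together with its ortho alkoxy oxygen, so the three six-membered chelates lose ethyl (to chloride) or benzyl (to pentamethylbenzene), while ring A C5–OCH3 and C4–OBn meet no free Lewis acid at one equivalent per chelate, and any early loss of the two remaining benzyl groups is made good in step 16.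

Step 16
Reactants: 28 dibenzyl tridepside
Product: 29 CNP0327242.0 (target tridepside)
Conditions: H2 (1 atm), 10% Pd/C, EtOAc–THF, rt
Reagents that add atoms: none
Why: Catalytic hydrogenolysis of the last benzyl ether and the benzyl ester under neutral conditions in a non-alcoholic solvent, which leaves both depside esters and the methyl ether untouched.

**Compound list**

1 | orsellinic acid | Cc1cc(O)cc(O)c1C(=O)O | starting material
2 | benzyl 2,4-dihydroxy-6-methylbenzoate | Cc1cc(O)cc(O)c1C(=O)OCc1ccccc1 | intermediate
3 | benzyl 2-hydroxy-4-(methoxymethoxy)-6-methylbenzoate | COCOc1cc(C)c(C(=O)OCc2ccccc2)c(O)c1 | intermediate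
4 | benzyl 2-(benzyloxy)-4-(methoxymethoxy)-6-methylbenzoate | COCOc1cc(C)c(C(=O)OCc2ccccc2)c(OCc2ccccc2)c1 | intermediate
5 | benzyl 2-(benzyloxy)-4-hydroxy-6-methylbenzoate | Oc1cc(C)c(C(=O)OCc2ccccc2)c(OCc2ccccc2)c1 | intermediate
6 | bromoacetyl bromide | O=C(Br)CBr | starting material
7 | benzyl 2-(benzyloxy)-4-(2-bromoacetoxy)-6-methylbenzoate | O=C(CBr)Oc1cc(C)c(C(=O)OCc2ccccc2)c(OCc2ccccc2)c1 | intermediate
8 | benzyl 2-(benzyloxy)-4-(2-diazoacetoxy)-6-methylbenzoate | [N-]=[N+]=CC(=O)Oc1cc(C)c(C(=O)OCc2ccccc2)c(OCc2ccccc2)c1 | intermediate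
9 | methacrolein | C=C(C)C=O | starting material
10 | (±)-benzyl 2-(benzyloxy)-4-[(2-diazo-3-hydroxy-4-methylpent-4-enoyl)oxy]-6-methylbenzoate (racemic, not isolated) | C=C(C)C(O)C(=[N+]=[N-])C(=O)Oc1cc(C)c(C(=O)OCc2ccccc2)c(OCc2ccccc2)c1 | intermediate
11 | benzyl 2-(benzyloxy)-4-[(2-diazo-4-methyl-3-oxopent-4-enoyl)oxy]-6-methylbenzoate | C=C(C)C(=O)C(=[N+]=[N-])C(=O)Oc1cc(C)c(C(=O)OCc2ccccc2)c(OCc2ccccc2)c1 | intermediate
12 | ethoxyacetylene | C#COCC | starting material
13 | vinylketene: ring C aryl 3-methyl-2-(oxomethylidene)but-3-enoate (not isolated) | C=C(C)C(=C=O)C(=O)Oc1cc(C)c(C(=O)OCc2ccccc2)c(OCc2ccccc2)c1 | intermediate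
14 | (±)-cyclobutenone: ring C aryl 2-ethoxy-4-oxo-1-(prop-1-en-2-yl)cyclobut-2-ene-1-carboxylate (racemic, not isolated) | CCOC1=CC(=O)C1(C(C)=C)C(=O)Oc1cc(C)c(C(=O)OCc2ccccc2)c(OCc2ccccc2)c1 | intermediate
15 | dienylketene: ring C aryl (2Z)-3-ethoxy-5-oxo-2-(prop-1-en-2-yl)penta-2,4-dienoate (not isolated) | O=C=C/C(OCC)=C(\C(C)=C)C(=O)Oc1cc(C)c(C(=O)OCc2ccccc2)c(OCc2ccccc2)c1 | intermediate
16 | cyclohexadienone: ring C aryl 6-ethoxy-2-methyl-4-oxocyclohexa-1,5-diene-1-carboxylate (not isolated) | CCOC1=CC(=O)CC(C)=C1C(=O)Oc1cc(C)c(C(=O)OCc2ccccc2)c(OCc2ccccc2)c1 | intermediate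
17 | benzyl 2-(benzyloxy)-4-[(2-ethoxy-4-hydroxy-6-methylbenzoyl)oxy]-6-methylbenzoate | CCOc1cc(O)cc(C)c1C(=O)Oc1cc(C)c(C(=O)OCc2ccccc2)c(OCc2ccccc2)c1 | intermediate
18 | 2,4-dihydroxy-6-methylbenzaldehyde | Cc1cc(O)cc(O)c1C=O | starting material
19 | 2,4-bis(benzyloxy)-6-methylbenzaldehyde | Cc1cc(OCc2ccccc2)cc(OCc2ccccc2)c1C=O | intermediate
20 | 2,4-bis(benzyloxy)-6-methylphenyl formate (not isolated) | Cc1cc(OCc2ccccc2)cc(OCc2ccccc2)c1OC=O | intermediate
21 | 2,4-bis(benzyloxy)-6-methylphenol | Cc1cc(OCc2ccccc2)cc(OCc2ccccc2)c1O | intermediate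
22 | 1,5-bis(benzyloxy)-2-methoxy-3-methylbenzene | COc1c(C)cc(OCc2ccccc2)cc1OCc1ccccc1 | intermediate
23 | [2,4-bis(benzyloxy)-5-methoxy-6-methylbenzylidene]dimethyliminium chloride (not isolated) | COc1c(OCc2ccccc2)cc(OCc2ccccc2)c(C=[N+](C)C)c1C.[Cl-] | intermediate
24 | 2,4-bis(benzyloxy)-5-methoxy-6-methylbenzaldehyde | COc1c(OCc2ccccc2)cc(OCc2ccccc2)c(C=O)c1C | intermediate
25 | 2,4-bis(benzyloxy)-5-methoxy-6-methylbenzoic acid | COc1c(OCc2ccccc2)cc(OCc2ccccc2)c(C(=O)O)c1C | intermediate
26 | 2,4-bis(benzyloxy)-5-methoxy-6-methylbenzoic trifluoroacetic anhydride (not isolated) | COc1c(OCc2ccccc2)cc(OCc2ccccc2)c(C(=O)OC(=O)C(F)(F)F)c1C | intermediate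
27 | fully protected tridepside | COc1c(OCc2ccccc2)cc(OCc2ccccc2)c(C(=O)Oc2cc(C)c(C(=O)Oc3cc(C)c(C(=O)OCc4ccccc4)c(OCc4ccccc4)c3)c(OCC)c2)c1C | intermediate
28 | dibenzyl tridepside | COc1c(OCc2ccccc2)cc(O)c(C(=O)Oc2cc(C)c(C(=O)Oc3cc(C)c(C(=O)OCc4ccccc4)c(O)c3)c(O)c2)c1C | intermediate
29 | CNP0327242.0 | COc1c(O)cc(O)c(C(=O)Oc2cc(C)c(C(=O)Oc3cc(C)c(C(=O)O)c(O)c3)c(O)c2)c1C | target

Total step count: 16.
Longest linear sequence: 11 steps (steps 1–8, then 14–16). The ring A branch (steps 9–13) joins at step 14.

**Steps most likely to fail**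

**1. Step 8.**
- What may go wrong: the dipolar adduct of ketene and alkyne may collapse through the ester oxygen or through the alkene terminus instead of forming the four-membered ring.
- Long-wavelength light may isomerise the diazo group rather than expel nitrogen.
- The acceptor-substituted ketene may dimerise before the alkyne reaches it.
- Fallback (known chemistry only): it sets out from 3 and 5 and comes back at 17. Phenol 3 is ethylated (EtI, K2CO3, DMF) to benzyl 2-ethoxy-4-(methoxymethoxy)-6-methylbenzoate F1. Its benzyl ester is hydrogenolysed (H2, Pd/C, EtOAc) to 2-ethoxy-4-(methoxymethoxy)-6-methylbenzoic acid F2. Steglich esterification of F2 with 5 (DCC, DMAP, CH2Cl2) gives the MOM-protected didepside F3. Catalytic HCl in MeOH–THF then frees ring B C4–OH and gives 17, so the remaining steps stay as written.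

**2. Step 15.**
- What may go wrong: boron may coordinate at the crowded ring A C5 oxygen and cause loss of the methyl ether.
- Displacement at the ethyl group is slow and may leave the ether cleavage incomplete.
- Benzyl cations may be transferred to the electron-rich rings.
- Fallback: it sets out from 17 and comes back at 29. The Lewis acid step is moved ahead of the coupling, to a compound that holds no methyl ether. Excess BCl3 with pentamethylbenzene strips the ethyl group and both benzyl groups from 17 to give lecanoric acid F4. BnBr and KHCO3 in DMF re-esterify the acid only and give benzyl lecanorate F5. The TFAA coupling with 25 (through 26) then acylates the single unchelated hydroxyl, ring B C4–OH, as in classical chelation-controlled depside couplings, and gives the tribenzyl tridepside F6. Hydrogenolysis (H2, Pd/C, EtOAc–THF) gives 29.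

**3. Step 7.**
- What may go wrong: the base may induce acyl transfer from the activated aryl ester.
- The aldol addition may reverse before oxidation.
- The diazo enone may cyclise onto its own alkene.
- Methacrolein may polymerise.
- Fallback: it sets out from 5 and comes back at 11, so that steps 5 to 7 are bypassed and the diazo group is put in last. Meldrum's acid is C-acylated with methacryloyl chloride (pyridine, CH2Cl2, 0 °C) to the acyl Meldrum's acid F7. Heating F7 with 5 in toluene releases an acylketene that the phenol traps, giving the ring C aryl 4-methyl-3-oxopent-4-enoate F8. Regitz diazo transfer (4-acetamidobenzenesulfonyl azide, Et3N, MeCN, 0 °C) gives 11.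

**Further compounds**

F1 | step 8 | benzyl 2-ethoxy-4-(methoxymethoxy)-6-methylbenzoate | CCOc1cc(OCOC)cc(C)c1C(=O)OCc1ccccc1
F2 | step 8 | 2-ethoxy-4-(methoxymethoxy)-6-methylbenzoic acid | CCOc1cc(OCOC)cc(C)c1C(=O)O
F3 | step 8 | benzyl 2-(benzyloxy)-4-{[2-ethoxy-4-(methoxymethoxy)-6-methylbenzoyl]oxy}-6-methylbenzoate | CCOc1cc(OCOC)cc(C)c1C(=O)Oc1cc(C)c(C(=O)OCc2ccccc2)c(OCc2ccccc2)c1
F4 | step 15 | lecanoric acid | Cc1cc(O)cc(O)c1C(=O)Oc1cc(C)c(C(=O)O)c(O)c1
F5 | step 15 | benzyl lecanorate | Cc1cc(O)cc(O)c1C(=O)Oc1cc(C)c(C(=O)OCc2ccccc2)c(O)c1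
F6 | step 15 | tribenzyl tridepside (ring A 2,4-di-O-benzyl, ring C benzyl ester, ring B and ring C C2–OH free) | COc1c(OCc2ccccc2)cc(OCc2ccccc2)c(C(=O)Oc2cc(C)c(C(=O)Oc3cc(C)c(C(=O)OCc4ccccc4)c(O)c3)c(O)c2)c1C
F7 | step 7 | 5-(1-hydroxy-2-methylprop-2-en-1-ylidene)-2,2-dimethyl-1,3-dioxane-4,6-dione | C=C(C)C(O)=C1C(=O)OC(C)(C)OC1=O
F8 | step 7 | benzyl 2-(benzyloxy)-6-methyl-4-[(4-methyl-3-oxopent-4-enoyl)oxy]benzoate | C=C(C)C(=O)CC(=O)Oc1cc(C)c(C(=O)OCc2ccccc2)c(OCc2ccccc2)c1
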